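South and north start from 0.51 M of electrophile and 2.00 equiv of protonated nucleophile, as eta and theta did, and they differ in free base.

the same everywhere: electrophile 0.51 M

| run | free base | protonated nucleophile | remark | time |
|---|---|---|---|---|
| eta | 1.4 equiv | 2 equiv | run made earlier |  |
| theta | 2.9 equiv | 2 equiv | run made earlier |  |
| south | 1.10 equiv | 2.00 equiv |  | 5.0 h |
| north | 2.20 equiv | 2.00 equiv |  | 5.0 h |

| run | time / h | electrophile / % | target / % |
|---|---|---|---|
| eta | 0.250 | 92 | 10 |
| eta | 0.833 | 77 | 21 |
| eta | 1.33 | 69 | 31 |
| eta | 2.00 | 62 | 39 |
| eta | 3.00 | 48 | 51 |
| eta | 4.00 | 42 | 57 |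
| eta | 5.00 | 34 | 66 |
| theta | 0.667 | 71 | 27 |
| theta | 1.33 | 56 | 43 |
| theta | 2.00 | 45 | 55 |
| theta | 3.00 | 31 | 69 |
| theta | 4.00 | 21 | 75 |
| theta | 5.00 | 17 | 83 |

(standard deviation of a reading: 1.5 percentage points)



- part of the electrophile that has reacted at the end, south
- part of the electrophile that has reacted at the end, north
- what raising the equivalents of free base from its lowest to its highest value here does to the part of the electrophile that has reacted (changes below 5 percentage points count as none) (no change / it rises / it falls)

I measure progress by L, a pseudo-first-order count:

L = ln(electrophile charged / electrophile left)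

The bench rule says that one equivalent of free base frees one equivalent of nucleophile, so L should go in step with the base charged. Eta left 34 % of its electrophile at 5.00 h and theta left 17 %, so:

L(eta) = 1.08
L(theta) = 1.77

The base rose 2.07-fold but L rose 1.64-fold, less. The rule therefore promises 89.3 % reacted in theta, where 83.0 % was read, with a scatter of 1.5 percentage points.

So the proportion fails across the span from eta to theta, and two runs can't show where inside that span the failure starts. I drop the proportion and carry the base order n, the slope of ln L against ln base, read from the two runs:

n = ln(L(theta)/L(eta)) / ln(base theta/base eta) = 0.681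

Scaling from eta, with south a stretch below eta's base and north between the runs:

L(south) = 0.915, so 59.9 % reacted
L(north) = 1.47, so 77.0 % reacted

The forecast gives 58 % (52 % to 63 %) for south, shaded from its own scaled 60 because “base depletion bites harder when little excess remains”, and 77 % (73 % to 81 %) for north, with the trend: it rises.

    acid set free + free base ⇌ salt of the base, settled at all times (K = 13600 M⁻¹)
    electrophile + nucleophile → acid set free + target (k = 0.506 M⁻¹ h⁻¹)
    acid set free → by-product carried off (k = 12.5 h⁻¹)
    target → over-reaction product (k = 1.64 × 10⁻⁴ h⁻¹)
    nucleophile + acid set free ⇌ protonated nucleophile, settled at all times (K = 210 M⁻¹)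

South gives 60.4 % and north 76.5 %; the part reacted: it rises, by 16 points. At the end of south, 1.3 % of the charged free base is still free, less than the 40 % of electrophile left. From south to north the base goes up 2.00-fold, which through n multiplies L by 1.60; the two answers give 1.56.

Now a neighbour like south, but with 1.90 equiv of free base: n gives L = 1.33, so 73.6 % reacted. That flask gives 72.5 %.

(The runs come from a simulation on assumed constants, and the scatter is random.)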